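**Retrosynthetic overview**

1. The target is a germacranolide whose ten-membered ring (C1–C10) is bridged by an ether oxygen between C5 and C10 (an 11-oxabicyclo[4.4.1]undecane) and trans-fused to an α-methylene-γ-lactone at C6/C7. Locants: C1 ketone, C2=C3, C4(=C15H2), C5 ether CH, C6 lactone O–CH, C7, C8 angelate CH, C9, C10 C(CH3)–O, C11(=C13H2), C12 lactone C=O.
2. Endgame disconnections: the angelate ester at C8 and the C1=O/C2=C3 enone, which go back to a C1 carbinol with a saturated C2–C3 bond.
3. Key disconnection: the ether bond O–C10 together with C6–C7. This unzips both oxepane rings, the carbocycle and the lactone to an acyclic farnesane: a 4,5:1,10-bis-epoxy C6-aldehyde carrying a 2-(trimethylsilylmethyl)acrylate at C7.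
4. Enabling feature: the C5 oxygen is 1,5-related to the methyl-bearing C10 through C4–C3–C2–C1 (two head-to-tail isoprene units, i.e. a 1,5-diepoxide whose tertiary carbons each face the next oxygen). C4 carries the methyl that becomes C15H2, and C6/C7 are the two chain ends.
5. Ring order: oxepane O/C5/C4/C3/C2/C1/C10 first (epoxide strain release), then oxepane O/C5/C6/C7/C8/C9/C10 (which closes the carbocycle at C6–C7), then the γ-lactone. The precursor comes from (2E,6E)-farnesyl acetate by C3 excision, proline α-aminoxylation/olefination and Sharpless and Shi epoxidations.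

Key step: step 12

Remark: the configuration is read from the SMILES as (5S,6S,7R,8R,10S) with a (Z)-2-methylbut-2-enoate (angelate); germacrane locants are used in the text for all intermediates.

**Step 1**
Reactants: 1 (2E,6E)-farnesyl acetate
Product: 2 (2E,6E)-10-bromo-11-hydroxy-3,7,11-trimethyldodeca-2,6-dien-1-yl acetate (racemic at the CHBr carbon)
Conditions: NBS, THF/H2O, 0 °C
Reagents that add atoms: N-bromosuccinimide O=C1CCC(=O)N1Br; water O
Why: Terminal-selective bromohydrin formation (Markovnikov opening of the bromonium ion by water) on the coiled polyene in aqueous medium, the 2,3-alkene being deactivated by the allylic acetate; the new stereocentre is racemic and is excised in step 3.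

**Step 2**
Reactants: 2 bromohydrin
Product: 3 (2E,6E)-10,11-epoxy-3,7,11-trimethyldodeca-2,6-dien-1-yl acetate (racemic epoxide)
Conditions: NaH, THF, 0 °C
Reagents that add atoms: none
Why: Intramolecular Williamson closure (3-exo-tet) of the tertiary alkoxide, with a non-nucleophilic base so that the acetate should survive.

**Step 3**
Reactants: 3 terminal epoxide
Product: 4 (2E,6E)-3,7-dimethyl-10-oxodeca-2,6-dien-1-yl acetate (C7 aldehyde; C6 acetate)
Conditions: H5IO6, THF/Et2O, 0 °C
Reagents that add atoms: none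
Why: Periodic acid should hydrolyse the terminal trisubstituted epoxide and cleave the resulting glycol in one flask (glycol cleavage), leaving the two internal alkenes and the allylic acetate untouched.

**Step 4**
Reactants: 5 trimethyl phosphonoacetate; 6 (iodomethyl)trimethylsilane
Product: 7 methyl 2-(dimethoxyphosphoryl)-3-(trimethylsilyl)propanoate (racemic)
Conditions: NaH, DME, 0 to 60 °C
Reagents that add atoms: none
Why: SN2 C-alkylation of the sodium phosphonoacetate carbanion by the primary α-silyl iodide.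

**Step 5**
Reactants: 4 aldehyde; 7 silylmethyl phosphonate
Product: 9 methyl (2Z,4R,6E,10E)-12-acetoxy-6,10-dimethyl-4-[(phenylamino)oxy]-2-[(trimethylsilyl)methyl]dodeca-2,6,10-trienoate, via α-anilinooxy aldehyde 8 (not isolated)
Conditions: PhNO, L-proline (20 mol %), DMSO, rt; then 7, LiCl, DBU, MeCN, 0 °C
Reagents that add atoms: nitrosobenzene O=Nc1ccccc1
Why: Proline-enamine α-aminoxylation (O-selective nitroso aldol through the acid-directed enamine transition state; L-proline should give 8R) trapped in situ by a Masamune–Roush Horner–Wadsworth–Emmons olefination, whose E-type selectivity should place C8 trans to the ester (2Z by CIP).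

**Step 6**
Reactants: 9 anilinooxy enoate
Product: 10 methyl (2Z,4R,6E,10E)-12-acetoxy-4-hydroxy-6,10-dimethyl-2-[(trimethylsilyl)methyl]dodeca-2,6,10-trienoate
Conditions: Cu(OAc)2 (30 mol %), MeOH, rt
Reagents that add atoms: none
Why: Copper-catalysed N–O cleavage of the O-alkyl N-aryl hydroxylamine; the stereocentre is untouched and the hydroxyl is trans to the ester across C7=C11, so no butenolide should form.

**Step 7**
Reactants: 10 γ-hydroxy enoate
Product: 11 methyl (2Z,4R,6E,10E)-12-acetoxy-4-[(tert-butyldimethylsilyl)oxy]-6,10-dimethyl-2-[(trimethylsilyl)methyl]dodeca-2,6,10-trienoate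
Conditions: TBSCl, imidazole, DMF, rt
Reagents that add atoms: tert-butyldimethylsilyl chloride CC(C)(C)[Si](C)(C)Cl
Why: Standard silyl ether formation; an ether (not an ester) on O8 is chosen so that this oxygen cannot compete as a neighbouring group in step 12.

**Step 8**
Reactants: 11 acetate
Product: 12 methyl (2Z,4R,6E,10E)-4-[(tert-butyldimethylsilyl)oxy]-12-hydroxy-6,10-dimethyl-2-[(trimethylsilyl)methyl]dodeca-2,6,10-trienoate
Conditions: K2CO3 (cat.), MeOH, 0 °C
Reagents that add atoms: none
Why: Carbonate-catalysed methanolysis (transesterification) of the primary allylic acetate; the methyl enoate exchanges degenerately and the silyl groups should tolerate these mild conditions.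

**Step 9**
Reactants: 12 allylic alcohol
Product: 13 methyl (2Z,4R,6E,10R,11R)-4-[(tert-butyldimethylsilyl)oxy]-10,11-epoxy-12-hydroxy-6,10-dimethyl-2-[(trimethylsilyl)methyl]dodeca-2,6-dienoate (germacrane 4R,5R epoxide)
Conditions: Ti(OiPr)4, D-(−)-diisopropyl tartrate, t-BuOOH, 4 Å molecular sieves, CH2Cl2, −20 °C
Reagents that add atoms: tert-butyl hydroperoxide CC(C)(C)OO
Why: Sharpless asymmetric epoxidation, chemoselective for the allylic alcohol alkene; the D-tartrate ligand should deliver oxygen to the face that gives the (4R,5R)-epoxide and so fixes C5.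

**Step 10**
Reactants: 13 epoxy alcohol
Product: 14 methyl (2Z,4R,6R,7R,10R,11R)-4-[(tert-butyldimethylsilyl)oxy]-6,7:10,11-diepoxy-12-hydroxy-6,10-dimethyl-2-[(trimethylsilyl)methyl]dodec-2-enoate (germacrane 1R,10R second epoxide)
Conditions: D-fructose-derived Shi ketone (30 mol %), KHSO5 (as Oxone), K2CO3, Bu4NHSO4, MeCN/dimethoxymethane/aq. Na2B4O7 buffer, 0 °C
Reagents that add atoms: potassium peroxymonosulfate [K+].[O-]S(=O)(=O)OO
Why: Shi epoxidation of the only electron-rich alkene left (the enoate alkene is inert to the dioxirane); the spiro transition state of the D-fructose ketone should give the (R,R)-epoxide of the (E)-trisubstituted alkene under reagent control.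

**Step 11**
Reactants: 14 bis-epoxy alcohol
Product: 15 methyl (2Z,4R,6R,7R,10R,11S)-4-[(tert-butyldimethylsilyl)oxy]-6,7:10,11-diepoxy-6,10-dimethyl-12-oxo-2-[(trimethylsilyl)methyl]dodec-2-enoate
Conditions: Dess–Martin periodinane, NaHCO3, CH2Cl2, 0 °C
Reagents that add atoms: none
Why: Dess–Martin oxidation under buffered, non-basic conditions; both epoxides should survive and C5 cannot epimerise because its hydrogen sits on the epoxide ring.

**Step 12**
Reactants: 15 bis-epoxy aldehyde
Product: 18 (1R,5S,6S,7S,8R,10S)-8-[(tert-butyldimethylsilyl)oxy]-5,10-epoxy-1-hydroxygermacra-4(15),11(13)-dien-12,6-olide, via oxepane aldehyde 16 (not isolated), via bicyclic dihydroxy ester 17 (not isolated)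
Conditions: BF3·OEt2 (2.5 equiv), 2,6-di-tert-butyl-4-methylpyridine (3 equiv), CH2Cl2, −78 to −20 °C; aq. NaHCO3; then camphorsulfonic acid (cat.), CH2Cl2, rt
Reagents that add atoms: none
Why: Proposed new method: BF3 should bind the electron-rich 1,10-epoxide rather than the inductively deactivated glycidic-aldehyde epoxide, whose oxygen then attacks tertiary C10 with inversion to give a bicyclic epoxonium ion that the hindered pyridine opens by anti elimination of a C15 methyl proton across the tertiary C4–O bond, so that strain release in two epoxides delivers the O–C10 ether, the 4(15)-methylene and the C1 carbinol of 16, whose BF3-bound aldehyde is then attacked by C7 of the allylsilane (SE2′, loss of Me3SiF) to form C6–C7 (17) before the C6 oxygen lactonises onto the ester. The closest known reactions are BF3-promoted endo-selective oxacyclisation cascades of 1,5-diepoxides to oxepanes through epoxonium ions (ended there by a carbonate oxygen, here by elimination as in the silyl triflate/amine isomerisation of epoxides to allylic silyl ethers) and the intramolecular Hosomi–Sakurai cyclisation of 2-(silylmethyl)acrylates onto aldehydes to give ring-fused α-methylene lactones. Ring closures: oxepane O/C5/C4/C3/C2/C1/C10 by 6-endo-tet epoxonium formation followed by C4–O cleavage (net 7-endo), oxepane O/C5/C6/C7/C8/C9/C10 (also the ten-membered carbocycle) by 7-exo-trig addition to the carbonyl, γ-lactone by 5-exo-trig acyl substitution. Stereocentres: C10 by SN2 inversion of the Shi epoxide, C5 carried over from the Sharpless epoxide because its C–O bond is never broken, C1 inherited and later oxidised away, C6 and C7 by a chair-like seven-membered transition state in which the C1–C4 bridge is axial at C5 and C10, the complexed carbonyl oxygen lies anti to the ring C5–O bond (Cornforth arrangement) and the C7 alkenyl and C8 silyloxy groups are pseudo-equatorial, which should give H6/H7 trans and H7/H8 cis. The step needs the cascade to run from C10 towards C4 (secured by the deactivated glycidic epoxide and the tertiary-cation character at C10), loss of a methyl proton rather than a ring C3–H or a hydride shift at C4 (hindered base, accessible methyl, cation destabilised by the neighbouring aldehyde), and attack of the allylsilane on one carbonyl face (cis disposition of CHO and the C9 chain on the first oxepane).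

**Step 13**
Reactants: 18 tricyclic carbinol
Product: 20 (2Z,5S,6S,7S,8R,10S)-8-[(tert-butyldimethylsilyl)oxy]-5,10-epoxy-1-oxogermacra-2,4(15),11(13)-trien-12,6-olide, via saturated C1 ketone 19 (not isolated)
Conditions: IBX (4 equiv), DMSO, 75 °C
Reagents that add atoms: none
Why: IBX oxidation of the carbinol followed by IBX dehydrogenation of the ketone in the same flask; only C2 carries α-hydrogens (C10 is quaternary), the new C2=C3 bond is conjugated with C4=C15 and its cis geometry is enforced by the seven-membered ring.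

**Step 14**
Reactants: 20 silyl ether
Product: 21 (2Z,5S,6S,7R,8R,10S)-5,10-epoxy-8-hydroxy-1-oxogermacra-2,4(15),11(13)-trien-12,6-olide
Conditions: HF·pyridine, pyridine/THF, 0 °C to rt
Reagents that add atoms: none
Why: Buffered fluoride desilylation, which should spare the dienone, the α-methylene lactone and the allylic ether; no stereocentre is touched (the C7 descriptor changes for CIP reasons only).

**Step 15**
Reactants: 21 C8 alcohol; 22 angelic acid
Product: 23 target, (2Z,5S,6S,7R,8R,10S)-8-angeloyloxy-5,10-epoxy-1-oxogermacra-2,4(15),11(13)-trien-12,6-olide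
Conditions: 2,4,6-trichlorobenzoyl chloride, Et3N, toluene, rt; then 21, 75 °C (no DMAP)
Reagents that add atoms: none
Why: Yamaguchi esterification through the mixed anhydride, run without DMAP so that the (Z)-angelate should be transferred without isomerisation to the tiglate; C8 keeps its configuration because only the acyl–O bond is formed.

**Compound list**

1 | (2E,6E)-farnesyl acetate | CC(=O)OC/C=C(\C)CC/C=C(\C)CCC=C(C)C | starting material
2 | (2E,6E)-10-bromo-11-hydroxy-3,7,11-trimethyldodeca-2,6-dien-1-yl acetate (racemic) | CC(=O)OC/C=C(\C)CC/C=C(\C)CCC(Br)C(C)(C)O | intermediate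
3 | (2E,6E)-10,11-epoxy-3,7,11-trimethyldodeca-2,6-dien-1-yl acetate (racemic) | CC(=O)OC/C=C(\C)CC/C=C(\C)CCC1OC1(C)C | intermediate
4 | (2E,6E)-3,7-dimethyl-10-oxodeca-2,6-dien-1-yl acetate | CC(=O)OC/C=C(\C)CC/C=C(\C)CCC=O | intermediate
5 | trimethyl phosphonoacetate | COC(=O)CP(=O)(OC)OC | starting material
6 | (iodomethyl)trimethylsilane | C[Si](C)(C)CI | starting material
7 | methyl 2-(dimethoxyphosphoryl)-3-(trimethylsilyl)propanoate (racemic) | COC(=O)C(C[Si](C)(C)C)P(=O)(OC)OC | intermediate
8 | (2E,6E,9R)-3,7-dimethyl-10-oxo-9-[(phenylamino)oxy]deca-2,6-dien-1-yl acetate | CC(=O)OC/C=C(\C)CC/C=C(\C)C[C@@H](ONc1ccccc1)C=O | intermediate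
9 | methyl (2Z,4R,6E,10E)-12-acetoxy-6,10-dimethyl-4-[(phenylamino)oxy]-2-[(trimethylsilyl)methyl]dodeca-2,6,10-trienoate | CC(=O)OC/C=C(\C)CC/C=C(\C)C[C@@H](ONc1ccccc1)/C=C(\C[Si](C)(C)C)C(=O)OC | intermediate
10 | methyl (2Z,4R,6E,10E)-12-acetoxy-4-hydroxy-6,10-dimethyl-2-[(trimethylsilyl)methyl]dodeca-2,6,10-trienoate | CC(=O)OC/C=C(\C)CC/C=C(\C)C[C@@H](O)/C=C(\C[Si](C)(C)C)C(=O)OC | intermediate
11 | methyl (2Z,4R,6E,10E)-12-acetoxy-4-[(tert-butyldimethylsilyl)oxy]-6,10-dimethyl-2-[(trimethylsilyl)methyl]dodeca-2,6,10-trienoate | CC(=O)OC/C=C(\C)CC/C=C(\C)C[C@@H](O[Si](C)(C)C(C)(C)C)/C=C(\C[Si](C)(C)C)C(=O)OC | intermediate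
12 | methyl (2Z,4R,6E,10E)-4-[(tert-butyldimethylsilyl)oxy]-12-hydroxy-6,10-dimethyl-2-[(trimethylsilyl)methyl]dodeca-2,6,10-trienoate | OC/C=C(\C)CC/C=C(\C)C[C@@H](O[Si](C)(C)C(C)(C)C)/C=C(\C[Si](C)(C)C)C(=O)OC | intermediate
13 | methyl (2Z,4R,6E,10R,11R)-4-[(tert-butyldimethylsilyl)oxy]-10,11-epoxy-12-hydroxy-6,10-dimethyl-2-[(trimethylsilyl)methyl]dodeca-2,6-dienoate | OC[C@H]1O[C@]1(C)CC/C=C(\C)C[C@@H](O[Si](C)(C)C(C)(C)C)/C=C(\C[Si](C)(C)C)C(=O)OC | intermediate
14 | methyl (2Z,4R,6R,7R,10R,11R)-4-[(tert-butyldimethylsilyl)oxy]-6,7:10,11-diepoxy-12-hydroxy-6,10-dimethyl-2-[(trimethylsilyl)methyl]dodec-2-enoate | OC[C@H]1O[C@]1(C)CC[C@H]1O[C@]1(C)C[C@@H](O[Si](C)(C)C(C)(C)C)/C=C(\C[Si](C)(C)C)C(=O)OC | intermediate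
15 | methyl (2Z,4R,6R,7R,10R,11S)-4-[(tert-butyldimethylsilyl)oxy]-6,7:10,11-diepoxy-6,10-dimethyl-12-oxo-2-[(trimethylsilyl)methyl]dodec-2-enoate | O=C[C@H]1O[C@]1(C)CC[C@H]1O[C@]1(C)C[C@@H](O[Si](C)(C)C(C)(C)C)/C=C(\C[Si](C)(C)C)C(=O)OC | intermediate
16 | methyl (2Z,4R)-4-[(tert-butyldimethylsilyl)oxy]-5-[(2S,3R,7S)-7-formyl-3-hydroxy-2-methyl-6-methylideneoxepan-2-yl]-2-[(trimethylsilyl)methyl]pent-2-enoate | O=C[C@H]1O[C@@](C)(C[C@@H](O[Si](C)(C)C(C)(C)C)/C=C(\C[Si](C)(C)C)C(=O)OC)[C@H](O)CCC1=C | intermediate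
17 | methyl (1R,5S,6S,7S,8R,10S)-8-[(tert-butyldimethylsilyl)oxy]-5,10-epoxy-1,6-dihydroxygermacra-4(15),11(13)-dien-12-oate | O[C@H]1[C@H](C(=C)C(=O)OC)[C@H](O[Si](C)(C)C(C)(C)C)C[C@]2(C)O[C@H]1C(=C)CC[C@H]2O | intermediate
18 | (1R,5S,6S,7S,8R,10S)-8-[(tert-butyldimethylsilyl)oxy]-5,10-epoxy-1-hydroxygermacra-4(15),11(13)-dien-12,6-olide | C=C1C(=O)O[C@H]2[C@H]1[C@H](O[Si](C)(C)C(C)(C)C)C[C@]1(C)O[C@H]2C(=C)CC[C@H]1O | intermediate
19 | (5S,6S,7S,8R,10S)-8-[(tert-butyldimethylsilyl)oxy]-5,10-epoxy-1-oxogermacra-4(15),11(13)-dien-12,6-olide | C=C1C(=O)O[C@H]2[C@H]1[C@H](O[Si](C)(C)C(C)(C)C)C[C@]1(C)O[C@H]2C(=C)CCC1=O | intermediate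
20 | (2Z,5S,6S,7S,8R,10S)-8-[(tert-butyldimethylsilyl)oxy]-5,10-epoxy-1-oxogermacra-2,4(15),11(13)-trien-12,6-olide | C=C1C(=O)O[C@H]2[C@H]1[C@H](O[Si](C)(C)C(C)(C)C)C[C@]1(C)O[C@H]2C(=C)C=CC1=O | intermediate
21 | (2Z,5S,6S,7R,8R,10S)-5,10-epoxy-8-hydroxy-1-oxogermacra-2,4(15),11(13)-trien-12,6-olide | C=C1C(=O)O[C@H]2[C@H]1[C@H](O)C[C@]1(C)O[C@H]2C(=C)C=CC1=O | intermediate
22 | angelic acid, (Z)-2-methylbut-2-enoic acid | C/C=C(/C)C(=O)O | starting material
23 | (2Z,5S,6S,7R,8R,10S)-8-angeloyloxy-5,10-epoxy-1-oxogermacra-2,4(15),11(13)-trien-12,6-olide | C=C1C(=O)O[C@H]2[C@H]1[C@H](OC(=O)/C(C)=C\C)C[C@]1(C)O[C@H]2C(=C)C=CC1=O | target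

**Step count and risks**

Total step count: 15. Longest linear sequence: 14 steps (steps 1–3 and 5–15, from 1 to 23); step 4 is a one-step branch.

Steps most likely to fail:

Step 12 (Proposed new method). Several processes could divert it:
- reversal of the cascade direction, with activation of the glycidic epoxide and 5-exo attack by the other epoxide oxygen to give a tetrahydrofuran;
- ionisation at C10 followed by a hydride shift;
- ionisation at C4 with capture by the C1 oxygen, or endocyclic instead of exocyclic proton loss;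
- poor facial selectivity when the allylsilane closes the second ring.

The fallback builds the same bonds one at a time with known reaction types, setting out from 13 and returning at 18. The primary hydroxyl of 13 would be silylated (TESCl, imidazole) to the triethylsilyl ether F1. TMSOTf/DBU isomerisation of the 4,5-epoxide (anti elimination across the tertiary C–O bond with loss of a methyl proton) should give the C5 trimethylsilyl ether of the 4(15)-en-5-ol F2. Shi epoxidation as in step 10 should give the (1R,10R)-epoxide F3. Camphorsulfonic acid in wet CH2Cl2 should cleave the trimethylsilyl ether and close the first ring by acid-mediated attack of the C5 hydroxyl on the tertiary epoxide carbon C10 with inversion, giving the oxepane carbinol F4. HF·pyridine would then remove the primary triethylsilyl group to give the oxepane diol F5, and TEMPO/PhI(OAc)2 should oxidise only the primary alcohol to aldehyde 16. This is closed by the BF3·OEt2 Hosomi–Sakurai reaction and lactonised to 18.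

Step 13. The tandem oxidation may stall at the ketone, or IBX may over-oxidise the allylic ether and methylene positions at 75 °C. The fallback separates the two events, from 18 to 20: Dess–Martin oxidation of 18 gives ketone 19, now isolated; soft enolisation (TMSOTf, Et3N) can only occur towards C2 and should give the C1 trimethylsilyl enol ether F6; Saegusa–Ito oxidation with Pd(OAc)2 in MeCN then delivers 20.

Step 5. The α-anilinooxy aldehyde may lose configurational integrity or eliminate during the slow olefination with the α-branched phosphonate. The fallback isolates stable intermediates, setting out from 4 and returning at 11 (bypassing 9 and 10):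
- α-aminoxylation of 4 followed by NaBH4 in the same flask should give the (R)-2-anilinooxy alcohol F7;
- Cu(OAc)2 in MeOH cleaves the N–O bond to the (R)-1,2-diol F8;
- TBSCl/imidazole gives the bis-silyl ether F9;
- HF·pyridine removes the primary silyl group selectively to give the primary alcohol F10;
- Dess–Martin oxidation gives the (R)-α-silyloxy aldehyde F11;
- Horner–Wadsworth–Emmons reaction with 7 (LiCl, DBU) gives 11.

**Further compounds**

F1 | step 12 | triethylsilyl ether of 13 | CC[Si](CC)(CC)OC[C@H]1O[C@]1(C)CC/C=C(\C)C[C@@H](O[Si](C)(C)C(C)(C)C)/C=C(\C[Si](C)(C)C)C(=O)OC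
F2 | step 12 | C5 trimethylsilyl ether of the 4(15)-en-5-ol (C6 triethylsilyl ether) | CC[Si](CC)(CC)OC[C@@H](O[Si](C)(C)C)C(=C)CC/C=C(\C)C[C@@H](O[Si](C)(C)C(C)(C)C)/C=C(\C[Si](C)(C)C)C(=O)OC
F3 | step 12 | (1R,10R)-epoxide of F2 | CC[Si](CC)(CC)OC[C@@H](O[Si](C)(C)C)C(=C)CC[C@H]1O[C@]1(C)C[C@@H](O[Si](C)(C)C(C)(C)C)/C=C(\C[Si](C)(C)C)C(=O)OC
F4 | step 12 | oxepane carbinol (C1 hydroxyl, C6 triethylsilyl ether) | CC[Si](CC)(CC)OC[C@H]1O[C@@](C)(C[C@@H](O[Si](C)(C)C(C)(C)C)/C=C(\C[Si](C)(C)C)C(=O)OC)[C@H](O)CCC1=C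
F5 | step 12 | oxepane diol (C1 and C6 hydroxyls) | OC[C@H]1O[C@@](C)(C[C@@H](O[Si](C)(C)C(C)(C)C)/C=C(\C[Si](C)(C)C)C(=O)OC)[C@H](O)CCC1=C
F6 | step 13 | C1 trimethylsilyl enol ether of 19 | C=C1C(=O)O[C@H]2[C@H]1[C@H](O[Si](C)(C)C(C)(C)C)C[C@]1(C)O[C@H]2C(=C)CC=C1O[Si](C)(C)C
F7 | step 5 | (2E,6E,9R)-10-hydroxy-3,7-dimethyl-9-[(phenylamino)oxy]deca-2,6-dien-1-yl acetate | CC(=O)OC/C=C(\C)CC/C=C(\C)C[C@@H](ONc1ccccc1)CO
F8 | step 5 | (2E,6E,9R)-9,10-dihydroxy-3,7-dimethyldeca-2,6-dien-1-yl acetate | CC(=O)OC/C=C(\C)CC/C=C(\C)C[C@@H](O)CO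
F9 | step 5 | (2E,6E,9R)-9,10-bis[(tert-butyldimethylsilyl)oxy]-3,7-dimethyldeca-2,6-dien-1-yl acetate | CC(=O)OC/C=C(\C)CC/C=C(\C)C[C@@H](O[Si](C)(C)C(C)(C)C)CO[Si](C)(C)C(C)(C)C
F10 | step 5 | (2E,6E,9R)-9-[(tert-butyldimethylsilyl)oxy]-10-hydroxy-3,7-dimethyldeca-2,6-dien-1-yl acetate | CC(=O)OC/C=C(\C)CC/C=C(\C)C[C@@H](O[Si](C)(C)C(C)(C)C)CO
F11 | step 5 | (2E,6E,9R)-9-[(tert-butyldimethylsilyl)oxy]-3,7-dimethyl-10-oxodeca-2,6-dien-1-yl acetate | CC(=O)OC/C=C(\C)CC/C=C(\C)C[C@@H](O[Si](C)(C)C(C)(C)C)C=O
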